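The retrosynthesis cuts four bonds in this order: the aryl–CH2 bond of the 3,4-dimethoxybenzyl group on C4, the O1–C5 bond of the lactone ring (O1, C2, C3, C4, C5), the exocyclic C3=CH(aryl) bond, and the C3–C4 bond.
Enabling feature: C4 carries two CH2 arms, ring carbon C5 (bound to O1) and the exocyclic benzylic CH2. If both arms are tied to one ether oxygen, C4 becomes C3 of a mirror-symmetric oxetane sitting beside the C2 carboxyl group on the sp2 carbon C3.
Forward: the oxetane is bought as oxetan-3-one. C3–C4 comes from olefination and hydrogenation, C3=CH from an aldol addition–elimination with protected vanillin, and hydrolysis gives the achiral (E)-2-(oxetan-3-yl)cinnamic acid.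
The lactone is the only ring made. It closes when the carboxyl oxygen opens one of the two enantiotopic oxetane CH2–O bonds, and the freed CH2OH arm becomes CH2Br, is joined to the veratryl ring by a base-free Negishi coupling, and the phenol is then unmasked.
Stereochemistry: the E alkene comes from the E1cB elimination and C4 (R in the target) comes only from the chiral phosphoric acid. Every later step avoids base and free radicals, so C4–H stays in place.
Key step: step 7

Assumption: the sense of induction of the phosphoric acid cannot be derived reliably. TRIP, 3,3'-bis(2,4,6-triisopropylphenyl)-1,1'-binaphthyl-2,2'-diyl hydrogen phosphate, is commercial in both hands and is used as the enantiomer that a first run shows to lead to (S)-14.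

Step 1
Reactants: 1 oxetan-3-one; 2 triethyl phosphonoacetate
Product: 4 ethyl 2-(oxetan-3-ylidene)acetate, via sodium phosphonoacetate carbanion 3 (not isolated)
Conditions: NaH, THF, 0 °C; then 1, 0 °C to rt
Reagents that add atoms: none
Why: Horner–Wadsworth–Emmons olefination of this strained, unhindered ketone is the standard entry to the known oxetanylidene acetate, and the symmetric ring raises no geometry question.

Step 2
Reactants: 4 ethyl 2-(oxetan-3-ylidene)acetate
Product: 5 ethyl 2-(oxetan-3-yl)acetate
Conditions: H2 (1 atm), 10% Pd/C, EtOAc, rt
Reagents that add atoms: none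
Why: Heterogeneous catalytic hydrogenation saturates the strained, electron-poor exocyclic alkene under neutral conditions that leave the oxetane C–O bonds and the ester alone.

Step 3
Reactants: 6 vanillin
Product: 7 3-methoxy-4-(methoxymethoxy)benzaldehyde
Conditions: MOMCl, i-Pr2NEt, CH2Cl2, 0 °C to rt
Reagents that add atoms: chloromethyl methyl ether, COCCl
Why: O-alkylation of the phenol (Williamson type) gives an acetal ether that, unlike an aryl silyl ether, survives the enolate, DBU and the warm hydroxide of step 6 and still falls to dilute acid at the end.

Step 4
Reactants: 5 ethyl 2-(oxetan-3-yl)acetate; 7 3-methoxy-4-(methoxymethoxy)benzaldehyde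
Product: 9 ethyl 3-hydroxy-3-[3-methoxy-4-(methoxymethoxy)phenyl]-2-(oxetan-3-yl)propanoate (racemic syn/anti mixture), via lithium enolate 8 (not isolated)
Conditions: LDA, THF, −78 °C; then 7, −78 °C; AcOH quench at −78 °C
Reagents that add atoms: none
Why: In this lithium enolate aldol addition the ring oxygen sits on the γ-carbon, so β-elimination is impossible, and the two new stereocentres need no control because both vanish in step 5.

Step 5
Reactants: 9 ethyl 3-hydroxy-3-[3-methoxy-4-(methoxymethoxy)phenyl]-2-(oxetan-3-yl)propanoate
Product: 11 ethyl (E)-3-[3-methoxy-4-(methoxymethoxy)phenyl]-2-(oxetan-3-yl)acrylate, via benzylic mesylate 10 (not isolated)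
Conditions: MsCl, Et3N, CH2Cl2, 0 °C; then DBU, 0 °C to rt
Reagents that add atoms: none
Why: Mesylation followed by DBU-induced E1cB elimination should expel the leaving group from the enolate conformer that keeps the aryl group away from the ester, giving the conjugated and thermodynamically preferred E alkene with the aryl group cis to the small, tied-back oxetane.

Step 6
Reactants: 11 ethyl (E)-3-[3-methoxy-4-(methoxymethoxy)phenyl]-2-(oxetan-3-yl)acrylate
Product: 13 (E)-3-[3-methoxy-4-(methoxymethoxy)phenyl]-2-(oxetan-3-yl)acrylic acid (achiral), via sodium carboxylate 12 (not isolated)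
Conditions: 2 M aq NaOH, THF/EtOH, 45 °C; then aq NaHSO4, 0 °C, pH 4–5, EtOAc extraction, evaporation below 20 °C, used the same day
Reagents that add atoms: sodium hydroxide, [Na+].[OH-]
Why: Oxetane and MOM ether are inert to this ester saponification, the material is safe as its carboxylate, and short cold acidification with bisulfate is the usual way to free oxetane acids before they can ring-open on their own.

Step 7
Reactants: 13 (E)-3-[3-methoxy-4-(methoxymethoxy)phenyl]-2-(oxetan-3-yl)acrylic acid
Product: 14 (S,E)-4-(hydroxymethyl)-3-[3-methoxy-4-(methoxymethoxy)benzylidene]dihydrofuran-2(3H)-one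
Conditions: the appropriate TRIP enantiomer (10 mol %), toluene (0.02 M), 0 °C to rt
Reagents that add atoms: none
Why: Proposed new method: the phosphoric acid should bind 13 as a hydrogen-bonded acid–acid pair in which its P=O oxygen holds the carboxyl proton and its P–OH proton sits on the oxetane oxygen, so that the carbonyl oxygen of the carboxyl group displaces the activated C–O bond by SN2 attack on CH2 with release of four-ring strain. The closest known reaction types are the chiral phosphoric acid catalysed desymmetrisation of 3-substituted oxetanes by tethered alcohols, the phosphoric acid catalysed opening of meso-epoxides by carboxylic acids and the racemic self-isomerisation of oxetane carboxylic acids to lactones, and what is new is a conjugated carboxylic acid as internal nucleophile in the enantioselective version. The lactone ring (O1, C2, C3, C4, C5) closes in the 5-exo-tet mode by forming O1–C5, and the departing oxetane oxygen becomes the hydroxyl of the CH2OH arm on C4. C4 is the only new stereocentre and is controlled by the catalyst alone, whose 3,3'-aryl pocket decides which of the two enantiotopic CH2–O bonds lines up with the carboxyl oxygen. The substrate helps because allylic 1,3-strain against the cis aryl group turns the oxetane C–H into the alkene plane, which places the two CH2 groups as mirror images above and below the flat acrylic acid with no bias of their own, and because the E alkene takes no part in the reaction. The selectivity needed is enantiotopic-group selection together with catalysed over uncatalysed opening, and the latter is secured by the weak acidity of the cinnamic acid relative to the catalyst, by high dilution against intermolecular opening and by the low temperature.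

Step 8
Reactants: 14 (S,E)-4-(hydroxymethyl)-3-[3-methoxy-4-(methoxymethoxy)benzylidene]dihydrofuran-2(3H)-one
Product: 15 (R,E)-4-(bromomethyl)-3-[3-methoxy-4-(methoxymethoxy)benzylidene]dihydrofuran-2(3H)-one
Conditions: CBr4, PPh3, CH2Cl2, 0 °C, directly after step 7
Reagents that add atoms: carbon tetrabromide, BrC(Br)(Br)Br
Why: The Appel reaction substitutes only the primary carbinol carbon under near-neutral conditions, so C4 is spatially unchanged (the descriptor becomes R through CIP priorities alone), and it removes the free hydroxyl that could otherwise racemise 14 by an acyl shift onto the second arm.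

Step 9
Reactants: 16 4-bromo-1,2-dimethoxybenzene
Product: 18 (3,4-dimethoxyphenyl)zinc bromide (titrated THF solution), via aryl Grignard reagent 17 (not isolated)
Conditions: Mg, THF, rt to 40 °C; then ZnBr2 (1.1 equiv), THF, 0 °C to rt
Reagents that add atoms: zinc bromide, Br[Zn]Br
Why: Grignard formation and transmetalation to zinc are routine and give an aryl nucleophile too weakly basic to attack the lactone or to remove the C4 proton.

Step 10
Reactants: 15 (R,E)-4-(bromomethyl)-3-[3-methoxy-4-(methoxymethoxy)benzylidene]dihydrofuran-2(3H)-one; 18 (3,4-dimethoxyphenyl)zinc bromide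
Product: 19 (R,E)-4-(3,4-dimethoxybenzyl)-3-[3-methoxy-4-(methoxymethoxy)benzylidene]dihydrofuran-2(3H)-one
Conditions: Pd-PEPPSI-IPr (2 mol %), LiBr, THF/NMP, rt
Reagents that add atoms: none
Why: Negishi coupling of unactivated primary alkyl bromides with arylzinc halides under a bulky Pd–NHC catalyst is a known room-temperature reaction in which SN2-type oxidative addition avoids a free homoallylic radical and fast reductive elimination should outrun β-hydride elimination, while the absence of the alkoxide base that the boronic acid variant requires protects the vinylogously acidic C4–H, so the stereocentre is carried through.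

Step 11
Reactants: 19 (R,E)-4-(3,4-dimethoxybenzyl)-3-[3-methoxy-4-(methoxymethoxy)benzylidene]dihydrofuran-2(3H)-one
Product: 20 (R,E)-4-(3,4-dimethoxybenzyl)-3-(4-hydroxy-3-methoxybenzylidene)dihydrofuran-2(3H)-one (CNP0146216.1)
Conditions: 2 M aq HCl, THF, 40 °C
Reagents that add atoms: none
Why: Acid hydrolysis of the aryl MOM acetal uses acid too dilute to enolise the lactone, to activate the arylidene carbon towards the veratryl ring or to cleave aryl methyl ethers, so (R)-C4 and the E alkene persist.

Compound list
1 | oxetan-3-one | O=C1COC1 | starting material
2 | triethyl phosphonoacetate | CCOC(=O)CP(=O)(OCC)OCC | starting material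
3 | sodium carbanion of triethyl phosphonoacetate | CCOC(=O)[CH-]P(=O)(OCC)OCC.[Na+] | intermediate
4 | ethyl 2-(oxetan-3-ylidene)acetate | CCOC(=O)C=C1COC1 | intermediate
5 | ethyl 2-(oxetan-3-yl)acetate | CCOC(=O)CC1COC1 | intermediate
6 | vanillin | COc1cc(C=O)ccc1O | starting material
7 | 3-methoxy-4-(methoxymethoxy)benzaldehyde | COCOc1ccc(C=O)cc1OC | intermediate
8 | lithium enolate of ethyl 2-(oxetan-3-yl)acetate | CCOC([O-])=CC1COC1.[Li+] | intermediate
9 | ethyl 3-hydroxy-3-[3-methoxy-4-(methoxymethoxy)phenyl]-2-(oxetan-3-yl)propanoate (racemic syn/anti mixture) | CCOC(=O)C(C1COC1)C(O)c1ccc(OCOC)c(OC)c1 | intermediate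
10 | ethyl 3-(methylsulfonyloxy)-3-[3-methoxy-4-(methoxymethoxy)phenyl]-2-(oxetan-3-yl)propanoate | CCOC(=O)C(C1COC1)C(OS(C)(=O)=O)c1ccc(OCOC)c(OC)c1 | intermediate
11 | ethyl (E)-3-[3-methoxy-4-(methoxymethoxy)phenyl]-2-(oxetan-3-yl)acrylate | COCOc1ccc(/C=C(/C(=O)OCC)C2COC2)cc1OC | intermediate
12 | sodium (E)-3-[3-methoxy-4-(methoxymethoxy)phenyl]-2-(oxetan-3-yl)acrylate | COCOc1ccc(/C=C(/C(=O)[O-])C2COC2)cc1OC.[Na+] | intermediate
13 | (E)-3-[3-methoxy-4-(methoxymethoxy)phenyl]-2-(oxetan-3-yl)acrylic acid | COCOc1ccc(/C=C(/C(=O)O)C2COC2)cc1OC | intermediate
14 | (S,E)-4-(hydroxymethyl)-3-[3-methoxy-4-(methoxymethoxy)benzylidene]dihydrofuran-2(3H)-one | COCOc1ccc(/C=C2/C(=O)OC[C@@H]2CO)cc1OC | intermediate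
15 | (R,E)-4-(bromomethyl)-3-[3-methoxy-4-(methoxymethoxy)benzylidene]dihydrofuran-2(3H)-one | COCOc1ccc(/C=C2/C(=O)OC[C@@H]2CBr)cc1OC | intermediate
16 | 4-bromo-1,2-dimethoxybenzene | COc1ccc(Br)cc1OC | starting material
17 | (3,4-dimethoxyphenyl)magnesium bromide | COc1ccc([Mg]Br)cc1OC | intermediate
18 | (3,4-dimethoxyphenyl)zinc bromide | COc1ccc([Zn]Br)cc1OC | intermediate
19 | (R,E)-4-(3,4-dimethoxybenzyl)-3-[3-methoxy-4-(methoxymethoxy)benzylidene]dihydrofuran-2(3H)-one | COCOc1ccc(/C=C2/C(=O)OC[C@@H]2Cc2ccc(OC)c(OC)c2)cc1OC | intermediate
20 | (R,E)-4-(3,4-dimethoxybenzyl)-3-(4-hydroxy-3-methoxybenzylidene)dihydrofuran-2(3H)-one | COc1cc(/C=C2/C(=O)OC[C@@H]2Cc2ccc(OC)c(OC)c2)ccc1O | target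

Total step count: 11.
Longest linear sequence: 9 steps from oxetan-3-one (steps 1, 2, 4, 5, 6, 7, 8, 10, 11).

Steps most likely to fail

Step 7 (the labelled step). Three processes could lower the enantiopurity:
- The catalyst pocket may not tell the two enantiotopic CH2–O bonds apart.
- The uncatalysed ring opening may compete.
- A slow acid-induced acyl shift between the two arms may erode the result afterwards.

The fallback uses known chemistry only, sets out from acid 13 and comes back at 14. Acid 13 is isomerised with a catalytic achiral Brønsted acid (diphenyl phosphate, CH2Cl2, rt). This is the known lactonisation of oxetane carboxylic acids, and it gives racemic (E)-4-(hydroxymethyl)-3-[3-methoxy-4-(methoxymethoxy)benzylidene]dihydrofuran-2(3H)-one F1. The primary alcohol is then resolved by lipase-catalysed acylation (Burkholderia cepacia lipase or another commercial lipase, vinyl acetate, MTBE, rt), a standard kinetic resolution for alcohols whose stereocentre is next to the carbinol carbon. The enzyme is chosen so that the unwanted enantiomer is converted into the (R)-acetate F2. The alcohol left over is 14 and is separated by chromatography. Half of the material is necessarily given up.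

Step 10. Oxidative addition at the β-branched primary carbon may be sluggish. β-Hydride elimination from the alkylpalladium species across C4 may also compete, which would erase the stereocentre.

The fallback sets out from alcohol 14, bypasses 15 and comes back at 19. Alcohol 14 is converted with Tf2O and 2,6-lutidine (CH2Cl2, −78 °C) into the (R)-primary triflate F3. F3 is treated cold (THF/Et2O, −78 to −30 °C) with bromomagnesium bis(3,4-dimethoxyphenyl)cuprate F4, made from two equivalents of Grignard reagent 17 and CuBr·SMe2. This is a stoichiometric SN2 substitution by a soft, weakly basic organocopper reagent. It needs no palladium alkyl, finishes at low temperature, and meets in the trisubstituted arylidene lactone only a poor conjugate acceptor.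

Step 5. Stereocontrol in the elimination may be incomplete. The very labile, electron-rich benzylic sulfonate may also solvolyse before elimination.

The fallback fixes the geometry by a stereoretentive coupling instead of an elimination, sets out from aldehyde 7 and comes back at 11. Wittig olefination of 7 with ethyl bromo(triphenylphosphoranylidene)acetate (CH2Cl2, rt) gives ethyl (Z)-2-bromo-3-[3-methoxy-4-(methoxymethoxy)phenyl]acrylate F5, in which aryl and ester groups are already trans. Negishi coupling of F5 then follows (Pd(OAc)2/CPhos, THF, rt). The partner is oxetan-3-ylzinc iodide F6, prepared from commercial 3-iodooxetane with Zn and LiCl. The coupling replaces bromine by the ring with retention of alkene geometry. Isomerisation of the secondary alkyl group through β-hydride elimination is disfavoured because it would have to form a four-membered-ring alkene.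

Further compounds
F1 | step 7 | racemic (E)-4-(hydroxymethyl)-3-[3-methoxy-4-(methoxymethoxy)benzylidene]dihydrofuran-2(3H)-one | COCOc1ccc(/C=C2/C(=O)OCC2CO)cc1OC
F2 | step 7 | [(R,E)-4-[3-methoxy-4-(methoxymethoxy)benzylidene]-5-oxotetrahydrofuran-3-yl]methyl acetate | COCOc1ccc(/C=C2/C(=O)OC[C@H]2COC(C)=O)cc1OC
F3 | step 10 | [(R,E)-4-[3-methoxy-4-(methoxymethoxy)benzylidene]-5-oxotetrahydrofuran-3-yl]methyl trifluoromethanesulfonate | COCOc1ccc(/C=C2/C(=O)OC[C@@H]2COS(=O)(=O)C(F)(F)F)cc1OC
F4 | step 10 | bromomagnesium bis(3,4-dimethoxyphenyl)cuprate | COc1ccc([Cu-]c2ccc(OC)c(OC)c2)cc1OC.[Mg+]Br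
F5 | step 5 | ethyl (Z)-2-bromo-3-[3-methoxy-4-(methoxymethoxy)phenyl]acrylate | COCOc1ccc(/C=C(\Br)C(=O)OCC)cc1OC
F6 | step 5 | oxetan-3-ylzinc iodide | I[Zn]C1COC1
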